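**Strategy**

Everything rests on seeing the lactone ring (O1, C2, C3, C4, C5) as an oxygen-expanded cyclobutanone: once the C3 hydroxyl and benzyl groups are removed, C3 and C5 are two methylene arms joining C4 to C2, one directly and one through O1. Deleting O1 makes them equivalent, so C4 comes from a prochiral carbon. One catalytic asymmetric Baeyer–Villiger oxidation therefore inserts O1, forms the five-membered ring and fixes C4. Its substrate is achiral 3-(1-arylvinyl)cyclobutanone 8, in which the alkene is a non-enolisable stand-in for the aroyl group. C4 then directs hydroxylation and benzylation at C3 before alkene cleavage and debenzylation.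

Key step: step 5

Assumption (chemistry): the sense of induction of the chiral acid cannot be predicted with confidence for an alkenyl-substituted cyclobutanone, so the (S)-acid written in step 5 stands for whichever antipode gives (S)-10; both antipodes are available.

**Route**

Step 1
Reactants: 1 methyl 3,3-dimethoxycyclobutane-1-carboxylate
Product: 2 N-methoxy-N-methyl-3,3-dimethoxycyclobutane-1-carboxamide
Conditions: MeNH(OMe)·HCl, i-PrMgCl, THF, −20 → 0 °C; aq. NH4Cl
Reagents that add atoms: N,O-dimethylhydroxylamine hydrochloride, CNOC.Cl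
Why: Aminolysis of the methyl ester by the chloromagnesium amide of N,O-dimethylhydroxylamine (Weinreb amide synthesis) is fast at low temperature, and the dimethyl ketal is inert to the basic medium.

Step 2
Reactants: 3 1-benzyloxy-4-bromo-2-methoxybenzene; 2 N-methoxy-N-methyl-3,3-dimethoxycyclobutane-1-carboxamide
Product: 6 (4-benzyloxy-3-methoxyphenyl)(3,3-dimethoxycyclobutyl)methanone, via arylmagnesium bromide 4 (not isolated), via magnesium hemiaminal chelate 5 (not isolated)
Conditions: 3, Mg, I2 (cat.), THF, 40 °C; then 2, THF, 0 °C → rt; aq. NH4Cl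
Reagents that add atoms: none
Why: Grignard addition to a Weinreb amide stops at the magnesium chelate 5, which releases the ketone only on work-up, so over-addition is avoided while the ketal keeps the ring carbonyl out of reach.

Step 3
Reactants: 6 (4-benzyloxy-3-methoxyphenyl)(3,3-dimethoxycyclobutyl)methanone
Product: 7 1-benzyloxy-4-[1-(3,3-dimethoxycyclobutyl)ethenyl]-2-methoxybenzene
Conditions: Ph3PCH3Br, KOt-Bu, THF, 0 → 60 °C
Reagents that add atoms: methyltriphenylphosphonium bromide, C[P+](c1ccccc1)(c1ccccc1)c1ccccc1.[Br-]
Why: Wittig methylenation with the non-stabilised ylide should convert the aryl ketone into the 1,1-disubstituted alkene; the ketal tolerates the base and no stereocentre is involved.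

Step 4
Reactants: 7 1-benzyloxy-4-[1-(3,3-dimethoxycyclobutyl)ethenyl]-2-methoxybenzene
Product: 8 3-[1-(4-benzyloxy-3-methoxyphenyl)ethenyl]cyclobutan-1-one
Conditions: TsOH·H2O (10 mol%), acetone/H2O 10:1, rt
Reagents that add atoms: water, O
Why: Acid-catalysed hydrolysis of the dimethyl ketal is far faster than protonation of the styrene at this dilute acidity, so the ketone should be released with the alkene intact.

Step 5
Reactants: 8 3-[1-(4-benzyloxy-3-methoxyphenyl)ethenyl]cyclobutan-1-one
Product: 10 (S)-4-[1-(4-benzyloxy-3-methoxyphenyl)ethenyl]oxolan-2-one, via Criegee adduct 9 (not isolated)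
Conditions: 30% aq. H2O2 (1.5 equiv), (S)-3,3′-di(pyren-1-yl)-H8-BINOL hydrogen phosphate (10 mol%), CHCl3, −40 °C
Reagents that add atoms: hydrogen peroxide, OO
Why: Hydrogen peroxide, activated by hydrogen bonding to the chiral phosphoric acid, adds to the strained carbonyl to give Criegee adduct 9, and one of the two enantiotopic ring methylenes then shifts from carbon to the proximal peroxide oxygen as water leaves (Baeyer–Villiger oxidation). The closest known reaction type is the chiral Brønsted acid-catalysed desymmetrising Baeyer–Villiger oxidation of 3-substituted cyclobutanones with aqueous hydrogen peroxide. The lactone ring is not closed by a cyclisation but arises by enlargement of the four-membered ring through this 1,2-shift, which creates the C2–O1 and O1–C5 bonds. C4 is a prochiral carbon in 8 and becomes stereogenic because the phosphate, bound to both the hydroxyl and the hydroperoxy group of 9, lets only one methylene lie antiperiplanar to the O–O bond, so its configuration is set by the catalyst antipode. The step needs chemoselectivity for the ketone over the electron-rich styrene, which ring strain (fast perhydrate formation) and the absence of any peracid should secure, while the low temperature keeps the acid from protonating the alkene. Regioselectivity is not an issue because the two candidate migrating groups are constitutionally identical.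

Step 6
Reactants: 10 (S)-4-[1-(4-benzyloxy-3-methoxyphenyl)ethenyl]oxolan-2-one
Product: 12 (3R,4S)-3-hydroxy-4-[1-(4-benzyloxy-3-methoxyphenyl)ethenyl]oxolan-2-one (trans epimer drawn), via sodium enolate 11 (not isolated)
Conditions: NaHMDS, THF, −78 °C; (±)-trans-3-phenyl-2-(phenylsulfonyl)oxaziridine, −78 °C; AcOH
Reagents that add atoms: 3-phenyl-2-(phenylsulfonyl)oxaziridine (Davis reagent), O=S(=O)(c1ccccc1)N1OC1c1ccccc1
Why: Electrophilic hydroxylation of the lactone enolate by the N-sulfonyloxaziridine (Davis oxidation) should install the C3 oxygen mainly anti to the C4 substituent; the C3 configuration is immaterial because C3 is made planar again in step 8, and C4 carries no acidic hydrogen.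

Step 7
Reactants: 13 4-benzyloxy-3-methoxybenzyl alcohol
Product: 14 4-benzyloxy-3-methoxybenzyl bromide
Conditions: PBr3, Et2O, 0 °C; used at once
Reagents that add atoms: phosphorus tribromide, BrP(Br)Br
Why: Primary benzylic alcohols are converted into bromides by PBr3 (substitution on the phosphite ester), and the aryl benzyl ether survives the brief, cold conditions.

Step 8
Reactants: 12 (3R,4S)-3-hydroxy-4-[1-(4-benzyloxy-3-methoxyphenyl)ethenyl]oxolan-2-one; 14 4-benzyloxy-3-methoxybenzyl bromide
Product: 16 (3S,4S)-3-[(4-benzyloxy-3-methoxyphenyl)methyl]-4-[1-(4-benzyloxy-3-methoxyphenyl)ethenyl]-3-hydroxyoxolan-2-one, via dilithium enediolate 15 (not isolated)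
Conditions: LDA (2.2 equiv), THF/DMPU, −78 → −40 °C; 14, −78 → −30 °C; AcOH
Reagents that add atoms: none
Why: Double deprotonation gives the alkoxide enolate 15, whose carbon is far more nucleophilic than its oxygens, and SN2 alkylation by the benzylic bromide (dianion alkylation of an α-hydroxy lactone) should occur on the face opposite the bulky C4 arylvinyl group, setting the quaternary C3 centre with benzyl trans to C4 (3S).

Step 9
Reactants: 16 (3S,4S)-3-[(4-benzyloxy-3-methoxyphenyl)methyl]-4-[1-(4-benzyloxy-3-methoxyphenyl)ethenyl]-3-hydroxyoxolan-2-one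
Product: 18 (3S,4S)-4-(4-benzyloxy-3-methoxybenzoyl)-3-[(4-benzyloxy-3-methoxyphenyl)methyl]-3-hydroxyoxolan-2-one, via vicinal diol 17 (not isolated)
Conditions: OsO4 (3 mol%), NaIO4, 2,6-lutidine, dioxane/H2O 3:1, rt
Reagents that add atoms: osmium tetroxide, O=[Os](=O)(=O)=O; sodium periodate, [Na+].[O-]I(=O)(=O)=O
Why: In this Lemieux–Johnson oxidation, osmium-catalysed dihydroxylation of the only alkene gives diol 17, which periodate cleaves to the aryl ketone; the buffered, near-neutral medium should avoid retro-aldol cleavage or β-elimination of the new β-hydroxy ketone, the benzyl ethers and arenes are not attacked, and quaternary C3 cannot epimerise.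

Step 10
Reactants: 18 (3S,4S)-4-(4-benzyloxy-3-methoxybenzoyl)-3-[(4-benzyloxy-3-methoxyphenyl)methyl]-3-hydroxyoxolan-2-one
Product: 19 (3S,4S)-3-hydroxy-4-(4-hydroxy-3-methoxybenzoyl)-3-[(4-hydroxy-3-methoxyphenyl)methyl]oxolan-2-one
Conditions: H2 (1 atm), 10% Pd/C, EtOAc, rt
Reagents that add atoms: none
Why: Catalytic hydrogenolysis cleaves both aryl benzyl ethers under neutral conditions that leave the base-sensitive aldol-type lactone and both stereocentres untouched; the electron-rich aryl ketone is reduced much more slowly, so the reaction is stopped once debenzylation is complete.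

**Compound list**

1 | methyl 3,3-dimethoxycyclobutane-1-carboxylate | COC(=O)C1CC(OC)(OC)C1 | starting material
2 | N-methoxy-N-methyl-3,3-dimethoxycyclobutane-1-carboxamide | CON(C)C(=O)C1CC(OC)(OC)C1 | intermediate
3 | 1-benzyloxy-4-bromo-2-methoxybenzene | COc1cc(Br)ccc1OCc1ccccc1 | starting material
4 | (4-benzyloxy-3-methoxyphenyl)magnesium bromide | COc1cc([Mg]Br)ccc1OCc1ccccc1 | intermediate (not isolated)
5 | bromomagnesium salt of the tetrahedral adduct of 4 with 2 (N,O-chelated hemiaminal, racemic) | COc1cc(C(O[Mg]Br)(N(C)OC)C2CC(OC)(OC)C2)ccc1OCc1ccccc1 | intermediate (not isolated)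
6 | (4-benzyloxy-3-methoxyphenyl)(3,3-dimethoxycyclobutyl)methanone | COc1cc(C(=O)C2CC(OC)(OC)C2)ccc1OCc1ccccc1 | intermediate
7 | 1-benzyloxy-4-[1-(3,3-dimethoxycyclobutyl)ethenyl]-2-methoxybenzene | C=C(C1CC(OC)(OC)C1)c1ccc(OCc2ccccc2)c(OC)c1 | intermediate
8 | 3-[1-(4-benzyloxy-3-methoxyphenyl)ethenyl]cyclobutan-1-one (achiral) | C=C(C1CC(=O)C1)c1ccc(OCc2ccccc2)c(OC)c1 | intermediate
9 | 1-hydroperoxy-3-[1-(4-benzyloxy-3-methoxyphenyl)ethenyl]cyclobutan-1-ol (Criegee adduct) | C=C(C1CC(O)(OO)C1)c1ccc(OCc2ccccc2)c(OC)c1 | intermediate (not isolated)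
10 | (S)-4-[1-(4-benzyloxy-3-methoxyphenyl)ethenyl]oxolan-2-one | C=C([C@H]1COC(=O)C1)c1ccc(OCc2ccccc2)c(OC)c1 | intermediate
11 | sodium enolate of 10 | C=C([C@H]1COC([O-])=C1)c1ccc(OCc2ccccc2)c(OC)c1.[Na+] | intermediate (not isolated)
12 | (3R,4S)-3-hydroxy-4-[1-(4-benzyloxy-3-methoxyphenyl)ethenyl]oxolan-2-one (trans epimer drawn; any cis epimer is carried on) | C=C([C@H]1COC(=O)[C@@H]1O)c1ccc(OCc2ccccc2)c(OC)c1 | intermediate
13 | 4-benzyloxy-3-methoxybenzyl alcohol | COc1cc(CO)ccc1OCc1ccccc1 | starting material
14 | 4-benzyloxy-3-methoxybenzyl bromide | COc1cc(CBr)ccc1OCc1ccccc1 | intermediate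
15 | dilithium enediolate of 12 | C=C([C@H]1COC([O-])=C1[O-])c1ccc(OCc2ccccc2)c(OC)c1.[Li+].[Li+] | intermediate (not isolated)
16 | (3S,4S)-3-[(4-benzyloxy-3-methoxyphenyl)methyl]-4-[1-(4-benzyloxy-3-methoxyphenyl)ethenyl]-3-hydroxyoxolan-2-one (benzyl trans to the C4 group) | COc1cc(C[C@@]2(O)C(=O)OC[C@@H]2C(=C)c2ccc(OCc3ccccc3)c(OC)c2)ccc1OCc1ccccc1 | intermediate
17 | (3S,4R)-3-[(4-benzyloxy-3-methoxyphenyl)methyl]-4-[1-(4-benzyloxy-3-methoxyphenyl)-1,2-dihydroxyethyl]-3-hydroxyoxolan-2-one (carbinol epimers) | COc1cc(C[C@@]2(O)C(=O)OC[C@@H]2C(O)(CO)c2ccc(OCc3ccccc3)c(OC)c2)ccc1OCc1ccccc1 | intermediate (not isolated)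
18 | (3S,4S)-4-(4-benzyloxy-3-methoxybenzoyl)-3-[(4-benzyloxy-3-methoxyphenyl)methyl]-3-hydroxyoxolan-2-one | COc1cc(C[C@@]2(O)C(=O)OC[C@@H]2C(=O)c2ccc(OCc3ccccc3)c(OC)c2)ccc1OCc1ccccc1 | intermediate
19 | (3S,4S)-3-hydroxy-4-(4-hydroxy-3-methoxybenzoyl)-3-[(4-hydroxy-3-methoxyphenyl)methyl]oxolan-2-one (CNP0321349.1) | COc1cc(C[C@@]2(O)C(=O)OC[C@@H]2C(=O)c2ccc(O)c(OC)c2)ccc1O | target

**Step count and risk**

Total steps: 10. Longest linear sequence: 9 steps (1, 2, 3, 4, 5, 6, 8, 9, 10, from compound 1); step 7 is a one-step side branch.

Steps most likely to fail: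

1. Step 5. The two enantiotopic methylene migrations may be poorly discriminated, because the ring substituent is an alkenyl group and not a plain aryl ring. The electron-rich styrene may also be protonated by the acid and then hydrated or rearranged. The fallback sets out from 8 and returns at 10. Ketone 8 is oxidised without a chiral catalyst by alkaline hydrogen peroxide (30% H2O2, NaOH, MeOH/H2O, 0 °C, then acidification to pH 3 to reclose the ring), a classical nucleophilic Baeyer–Villiger oxidation of cyclobutanones that leaves isolated alkenes alone. This should give the racemic lactone F1, whose enantiomers are separated by preparative chromatography on a chiral stationary phase; the (S)-enantiomer is 10. Half of the material is lost, but stereocontrol no longer depends on a catalyst.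

2. Step 8. The second deprotonation may be incomplete, the alkoxide oxygen may be benzylated in competition with carbon, or the facial bias of the enediolate may be weak. The fallback sets out from 12 and returns at 16. The hydroxyl group of 12 is silylated (TESCl, imidazole, DMF, rt) to the triethylsilyl ether F2. Its mono-enolate (LDA, THF, −78 °C) is alkylated with 14, again anti to the C4 group, to the fully protected quaternary lactone F3. The silyl group is then removed at the alkene stage, where base is still tolerated (TBAF, AcOH, THF, 0 °C), to give 16. This costs two extra steps but avoids the dianion.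

3. Step 10. Over-reduction of the aryl ketone (to the carbinol or the methylene compound) may compete with O-debenzylation. The fallback sets out from 18 and returns at 19. Both benzyl ethers are cleaved without hydrogen by BCl3 in the presence of pentamethylbenzene as cation scavenger (CH2Cl2, −78 °C), a Lewis-acid dealkylation that spares ketones and, at this temperature, aryl methyl ethers; aqueous work-up should give 19 directly.

**Further compounds**

F1 | step 5 | racemic 4-[1-(4-benzyloxy-3-methoxyphenyl)ethenyl]oxolan-2-one | C=C(C1COC(=O)C1)c1ccc(OCc2ccccc2)c(OC)c1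
F2 | step 8 | (3R,4S)-4-[1-(4-benzyloxy-3-methoxyphenyl)ethenyl]-3-(triethylsilyloxy)oxolan-2-one | C=C([C@H]1COC(=O)[C@@H]1O[Si](CC)(CC)CC)c1ccc(OCc2ccccc2)c(OC)c1
F3 | step 8 | (3S,4S)-3-[(4-benzyloxy-3-methoxyphenyl)methyl]-4-[1-(4-benzyloxy-3-methoxyphenyl)ethenyl]-3-(triethylsilyloxy)oxolan-2-one | COc1cc(C[C@@]2(O[Si](CC)(CC)CC)C(=O)OC[C@@H]2C(=C)c2ccc(OCc3ccccc3)c(OC)c2)ccc1OCc1ccccc1
F0 | step 10 | none | none
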